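## Retrosynthetic overview

- Germacranolide numbering is used throughout (C6 lactone carbinol; C7 bears C11–C13; C8 acyloxy; C9 hydroxy; C14 on C10; C15 on C4). The strategy rests on the Z-trisubstituted C1=C10 alkene of the ten-membered carbocycle: C1 and C10 are first bridged by sulfur in an eleven-membered sulfone, and SO2 is then extruded (Ramberg–Bäcklund).
- The eleven-membered ring is closed by S-alkylation of a C10 thiolate with the C1 halide. The sulfur is put on C10 early by thioacid opening of an epoxide, carried as the thioacetate, and unveiled in the DIBAL step that also opens the lactone.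
- The C6–C7 bond and both stereocentres come from allylboration of a geranyl-derived C1–C6 enal with a γ-substituted 2-(methoxycarbonyl)allylboronate. C8 and C9 come from a Sharpless kinetic resolution of hexa-1,4-dien-3-ol.
- Ring order: eleven-membered thiacycle, then ten-membered carbocycle (ring contraction), then cis-fused α-methylene-γ-lactone (oxidative lactonisation). The O8 side-chain acid (from an Evans allylation) is attached after that and O9 is freed last.

Key step: step 21

Remark on the chemistry: C10 of the sulfone is destroyed in the contraction, so the single (10R) epimer that the epoxide opening delivers is used as it comes. Centres that are later removed (epoxide of step 1, diols before cleavage, the Baylis–Hillman carbinol) are carried as mixtures. Open-chain intermediates keep the germacrane locants and simply lack the C1–C10 bond.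

## Route

Step 1
Reactants: 1 geranyl acetate
Product: 2 6,7-epoxygeranyl acetate (racemic at the epoxide)
Conditions: mCPBA (1.05 equiv), NaHCO3, CH2Cl2, 0 °C
Reagents that add atoms: 3-chloroperbenzoic acid, O=C(OO)c1cccc(Cl)c1
Why: Prilezhaev epoxidation with one equivalent of peracid is selective for the electron-rich remote 6,7-alkene over the 2,3-alkene deactivated by the allylic acetate.

Step 2
Reactants: 2 6,7-epoxygeranyl acetate
Product: 4 (2E)-3-methyl-6-oxohex-2-en-1-yl acetate, via diol 3 (not isolated)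
Conditions: H5IO6, THF/H2O, 0 °C → rt
Reagents that add atoms: none
Why: Periodic acid hydrolyses the epoxide to the vicinal diol and cleaves it in the same flask (Malaprade glycol cleavage), which removes the terminal carbon as acetone and leaves the future C1 as an aldehyde.

Step 3
Reactants: 4 (2E)-3-methyl-6-oxohex-2-en-1-yl acetate
Product: 5 (2E)-6-hydroxy-3-methylhex-2-en-1-yl acetate
Conditions: NaBH4, MeOH, 0 °C
Reagents that add atoms: none
Why: Borohydride reduction of the aldehyde gives the primary alcohol and leaves the allylic acetate untouched at 0 °C.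

Step 4
Reactants: 5 (2E)-6-hydroxy-3-methylhex-2-en-1-yl acetate
Product: 6 (2E)-6-chloro-3-methylhex-2-en-1-yl acetate
Conditions: PPh3, N-chlorosuccinimide, CH2Cl2, 0 °C → rt
Reagents that add atoms: N-chlorosuccinimide, O=C1CCC(=O)N1Cl
Why: Appel-type chlorination through the alkoxyphosphonium salt gives the robust C1 chloride that is carried unchanged to the macrocyclisation.

Step 5
Reactants: 6 (2E)-6-chloro-3-methylhex-2-en-1-yl acetate
Product: 7 (2E)-6-chloro-3-methylhex-2-en-1-ol
Conditions: K2CO3 (cat.), MeOH, rt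
Reagents that add atoms: none
Why: Base-catalysed transesterification frees the allylic alcohol, and the primary chloride is inert to carbonate in methanol at room temperature.

Step 6
Reactants: 7 (2E)-6-chloro-3-methylhex-2-en-1-ol
Product: 8 (2E)-6-chloro-3-methylhex-2-enal (C1–C6 enal; Cl on C1, CHO is C6)
Conditions: MnO2, CH2Cl2, rt
Reagents that add atoms: none
Why: Allylic oxidation with MnO2 gives the enal without isomerising the E-trisubstituted C4=C5 alkene.

Step 7
Reactants: 9 (E)-but-2-enal; 10 vinylmagnesium bromide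
Product: 11 rac-(4E)-hexa-1,4-dien-3-ol
Conditions: THF, −78 → 0 °C; aq. NH4Cl
Reagents that add atoms: none
Why: 1,2-Grignard addition of the hard vinyl nucleophile to the enal gives the racemic bis-allylic alcohol.

Step 8
Reactants: 11 rac-(4E)-hexa-1,4-dien-3-ol
Product: 12 (1S)-1-[(2S,3S)-3-methyloxiran-2-yl]prop-2-en-1-ol
Conditions: Ti(Oi-Pr)4, L-(+)-diisopropyl tartrate, t-BuOOH (0.55 equiv), 4 Å molecular sieves, CH2Cl2, −20 °C
Reagents that add atoms: tert-butyl hydroperoxide, CC(C)(C)OO
Why: Sharpless asymmetric epoxidation in kinetic-resolution mode should epoxidise the (S)-alcohol fast on its E-propenyl group to the erythro epoxy alcohol, which fixes C8 and C9 (and C10), while the (R)-alcohol and the intrinsically slow vinyl group stay behind.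

Step 9
Reactants: 12 (1S)-1-[(2S,3S)-3-methyloxiran-2-yl]prop-2-en-1-ol
Product: 13 (2R,3S)-2-[(1S)-1-(4-methoxybenzyloxy)prop-2-en-1-yl]-3-methyloxirane
Conditions: NaH, PMBCl, n-Bu4NI (cat.), THF, 0 °C → rt
Reagents that add atoms: 4-methoxybenzyl chloride, COc1ccc(CCl)cc1
Why: Williamson etherification of the alkoxide protects O8, and in aprotic medium at 0 °C alkylation should outrun Payne rearrangement.

Step 10
Reactants: 13 (2R,3S)-2-[(1S)-1-(4-methoxybenzyloxy)prop-2-en-1-yl]-3-methyloxirane
Product: 14 S-[(2R,3S,4S)-3-hydroxy-4-(4-methoxybenzyloxy)hex-5-en-2-yl] ethanethioate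
Conditions: AcSH (3 equiv), BHT (cat.), degassed toluene, dark, 45 °C (no base)
Reagents that add atoms: thioacetic acid, CC(=O)S
Why: Thioacid opening of the trans-epoxide by SN2 attack at C10, the carbon remote from the branched and inductively deactivating C8 ether, sets the C10–S bond with inversion and frees O9; base-free, radical-free conditions are chosen to suppress S-to-O acetyl migration and thiol–ene addition to the vinyl group.

Step 11
Reactants: 14 S-[(2R,3S,4S)-3-hydroxy-4-(4-methoxybenzyloxy)hex-5-en-2-yl] ethanethioate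
Product: 15 S-[(2R,3S,4S)-3-(tert-butyldimethylsilyloxy)-4-(4-methoxybenzyloxy)hex-5-en-2-yl] ethanethioate
Conditions: TBSOTf, 2,6-lutidine, CH2Cl2, −78 °C
Reagents that add atoms: tert-butyldimethylsilyl triflate, CC(C)(C)[Si](C)(C)OS(=O)(=O)C(F)(F)F
Why: Low-temperature silylation with the silyl triflate and a hindered base caps O9 before any acyl shift from sulfur can occur.

Step 12
Reactants: 15 S-[(2R,3S,4S)-3-(tert-butyldimethylsilyloxy)-4-(4-methoxybenzyloxy)hex-5-en-2-yl] ethanethioate
Product: 17 S-[(2R,3S,4R)-3-(tert-butyldimethylsilyloxy)-4-(4-methoxybenzyloxy)-5-oxopentan-2-yl] ethanethioate, via diol 16 (not isolated)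
Conditions: OsO4 (cat.), NaIO4, 2,6-lutidine, dioxane/H2O, rt
Reagents that add atoms: osmium tetroxide, O=[Os](=O)(=O)=O (catalytic, reoxidised by sodium periodate, [Na+].[O-]I(=O)(=O)=O)
Why: Lemieux–Johnson cleavage (osmylation, then periodate cleavage of the diol) turns the vinyl group into the C7 aldehyde under neutral conditions that spare the thioester and the PMB ether.

Step 13
Reactants: 17 S-[(2R,3S,4R)-3-(tert-butyldimethylsilyloxy)-4-(4-methoxybenzyloxy)-5-oxopentan-2-yl] ethanethioate; 18 methyl propiolate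
Product: 20 methyl (4S,5S,6R)-6-(acetylsulfanyl)-5-(tert-butyldimethylsilyloxy)-3-hydroxy-4-(4-methoxybenzyloxy)-2-methylideneheptanoate (C3 epimers), via vinylalane 19 (not isolated)
Conditions: i-Bu2AlH (1.0 equiv), NMO, THF, 0 °C, then 18 (1.1 equiv); then 17, 0 °C → rt
Reagents that add atoms: none
Why: Vinylalumination (the α-aluminoacrylate from hydroalumination of the propiolate adds to the aldehyde) gives the Morita–Baylis–Hillman-type adduct without a nucleophilic amine that could attack the thioester; the configuration of the new carbinol is irrelevant because it becomes sp2 in step 15.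

Step 14
Reactants: 20 Baylis–Hillman-type alcohol
Product: 21 methyl (4S,5S,6R)-3-acetoxy-6-(acetylsulfanyl)-5-(tert-butyldimethylsilyloxy)-4-(4-methoxybenzyloxy)-2-methylideneheptanoate (C3 epimers)
Conditions: Ac2O, pyridine, DMAP (cat.), CH2Cl2, 0 °C
Reagents that add atoms: acetic anhydride, CC(=O)OC(C)=O
Why: DMAP-catalysed acetylation turns the allylic hydroxyl into the leaving group for the SN2′ displacement.

Step 15
Reactants: 21 allylic acetate
Product: 22 methyl (2E,4S,5S,6R)-6-(acetylsulfanyl)-5-(tert-butyldimethylsilyloxy)-4-(4-methoxybenzyloxy)-2-[(4,4,5,5-tetramethyl-1,3,2-dioxaborolan-2-yl)methyl]hept-2-enoate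
Conditions: B2pin2, CuCl, LiCl, KOAc, DMF, rt
Reagents that add atoms: bis(pinacolato)diboron, CC1(C)OB(OC1(C)C)B1OC(C)(C)C(C)(C)O1
Why: The boryl copper species pinB–Cu attacks the acrylate terminus in an SN2′ addition–elimination, and acetate departs to give the preferred trisubstituted alkene with C8 trans to the ester and cis to CH2Bpin, as known for Baylis–Hillman acetates.

Step 16
Reactants: 22 allylboronate; 8 (2E)-6-chloro-3-methylhex-2-enal
Product: 24 C1-chloro C10-thioacetate cis-α-methylene-γ-lactone (6S,7S,8S,9S,10R), via borate 23 (not isolated)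
Conditions: 8 (1.5 equiv), toluene, 90 °C; then PPTS (cat.), 60 °C
Reagents that add atoms: none
Why: Carbonyl allylboration through a closed chair (Zimmerman–Traxler) transition state places C8, cis to the boryl-methyl arm, axial, so O6 and C11 end up anti along C5–C8 (cis-lactone), while allylic 1,3-strain holds H8 in the alkene plane so that the enal should add anti to the bulky C9 branch and give the C11/O8 anti relationship; the borate then acylates itself to the lactone.

Step 17
Reactants: 24 cis-α-methylene-γ-lactone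
Product: 25 C10-thiol 6,12-diol (6S,7S,8S,9S,10R)
Conditions: i-Bu2AlH (6 equiv, inverse addition), CH2Cl2, −78 → −20 °C; aq. potassium sodium tartrate
Reagents that add atoms: none
Why: Excess DIBAL reduces the α-methylene lactone by 1,2-hydride delivery to the 2-methylene-1,4-diol and at the same time cleaves the thioacetate reductively, so the C10 thiol appears only when no Michael acceptor is left.

Step 18
Reactants: 25 C10-thiol 6,12-diol
Product: 26 C10-thiol 6,12-bis(triethylsilyl) ether (6S,7R,8S,9S,10R)
Conditions: Et3SiCl, imidazole, DMAP (cat.), DMF, 0 °C → rt; MeOH/aq. NaHCO3 work-up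
Reagents that add atoms: chlorotriethylsilane, CC[Si](CC)(CC)Cl
Why: Silylation converts both hydroxyls into TES ethers, and any S–Si bond formed is cleaved again in the methanolic work-up, so the thiol is left free.

Step 19
Reactants: 26 C10-thiol bis-TES ether
Product: 28 eleven-membered cyclic sulfide (6S,7R,8S,9S,10R), via iodide 27 (not isolated)
Conditions: Cs2CO3, NaI, degassed DMF (1 mM, syringe-pump addition of 26), 45 °C
Reagents that add atoms: none
Why: Finkelstein exchange gives the primary iodide in situ and the soft caesium thiolate closes the eleven-membered thioether by intramolecular SN2 under high dilution, a closure helped by the caesium effect and free of competing alkoxide nucleophiles.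

Step 20
Reactants: 28 eleven-membered cyclic sulfide
Product: 30 eleven-membered cyclic sulfone (6S,7R,8S,9S,10R), via sulfoxide 29 (not isolated)
Conditions: 30% H2O2, Na2WO4·2H2O (cat.), NaHCO3, MeOH/THF, 0 °C → rt
Reagents that add atoms: hydrogen peroxide, OO
Why: Na2WO4-catalysed peroxide oxidation takes the sulfide through the sulfoxide to the sulfone, sulfur being far more nucleophilic than the unactivated alkenes under buffered conditions.

Step 21
Reactants: 30 eleven-membered cyclic sulfone
Product: 33 protected (1(10)Z,4E)-cyclodecadiene (6S,7R,8S,9R), via bromosulfone 31 (not isolated), via episulfone 32 (not isolated)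
Conditions: KOH/Al2O3, CBr2F2, t-BuOH/CH2Cl2, 0 °C → rt
Reagents that add atoms: none
Why: Hydroxide on alumina deprotonates the sulfone at the unhindered C1 methylene, the carbanion is brominated by CBr2F2 to 31, and deprotonation at C10 with intramolecular displacement of bromide (1,3-elimination) gives thiirane 1,1-dioxide 32, which loses SO2 in a cheletropic step to form the C1=C10 bond; this is the Ramberg–Bäcklund reaction in its in situ halogenation variant, known for dialkyl and medium-ring sulfones. The ten-membered carbocycle is closed by ring contraction: the C1–C10 bond forms by 3-exo-tet closure inside the existing eleven-membered ring, so no high-dilution carbon–carbon macrocyclisation is needed. No stereocentre is created and C10 is destroyed, so the only stereochemical element set here is the alkene geometry. The step needs the Z geometry, which should follow because the kinetically formed episulfone has C2 and C9 cis on the three-membered ring (a trans-fused thiirane in a ring of this size is much more strained) and the weak heterogeneous base does not epimerise it before SO2 is lost. It also needs ring closure to outrun β-elimination of the C9 silyloxy group from the C10 carbanion and a second bromination at C1; the proximity of the C1–Br bond, the poor leaving ability of the hindered silyloxide and the mild brominating agent favour the 1,3-elimination, and the TES, TBS and PMB ethers are stable to KOH in t-BuOH.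

Step 22
Reactants: 33 protected (1(10)Z,4E)-cyclodecadiene
Product: 34 6,12-diol (6S,7S,8S,9R)
Conditions: HF·pyridine, pyridine, THF, 0 °C
Reagents that add atoms: none
Why: Buffered fluoride at 0 °C cleaves the two TES ethers selectively in the presence of the more hindered secondary TBS ether and avoids protic acid on the transannularly reactive 1(10),4-diene.

Step 23
Reactants: 34 6,12-diol
Product: 37 O8-PMB O9-TBS cis-fused 6,12-olide (6S,7S,8S,9R), via hydroxyenal 35 (not isolated), via lactol 36 (not isolated)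
Conditions: TEMPO (cat.), PhI(OAc)2, CH2Cl2, rt
Reagents that add atoms: none
Why: Oxoammonium (TEMPO) oxidation is selective for the primary allylic alcohol, the aldehyde is trapped by O6 as the γ-lactol and this is oxidised on to the α-methylene-γ-butyrolactone; O8 is blocked as its PMB ether, so only the 6,12-lactone can form.

Step 24
Reactants: 37 O8-PMB O9-TBS 6,12-olide
Product: 38 8-hydroxy O9-TBS 6,12-olide (6S,7R,8S,9R)
Conditions: DDQ, CH2Cl2/pH 7 buffer, 0 °C
Reagents that add atoms: none
Why: Oxidative cleavage of the PMB ether by DDQ through the benzylic oxocarbenium ion under buffered conditions frees O8 alone.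

Step 25
Reactants: 39 (S)-4-benzyl-3-propionyloxazolidin-2-one; 40 allyl iodide
Product: 41 (S)-4-benzyl-3-[(R)-2-methylpent-4-enoyl]oxazolidin-2-one
Conditions: NaN(SiMe3)2, THF, −78 °C; then 40, −78 → −40 °C
Reagents that add atoms: none
Why: Evans asymmetric alkylation, in which the chelated Z-sodium enolate is allylated on the face away from the benzyl group, sets the (R) methyl-bearing centre of the side chain.

Step 26
Reactants: 41 (S)-4-benzyl-3-[(R)-2-methylpent-4-enoyl]oxazolidin-2-one
Product: 42 (R)-2-methylpent-4-en-1-ol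
Conditions: LiBH4, Et2O, H2O (1 equiv), 0 °C
Reagents that add atoms: none
Why: Reductive removal of the auxiliary with LiBH4 gives the primary alcohol without epimerisation and returns the oxazolidinone.

Step 27
Reactants: 42 (R)-2-methylpent-4-en-1-ol; 43 stearoyl chloride
Product: 44 (R)-2-methylpent-4-en-1-yl octadecanoate
Conditions: Et3N, DMAP (cat.), CH2Cl2, 0 °C → rt
Reagents that add atoms: none
Why: Acylation of the primary alcohol with the acid chloride installs the stearate.

Step 28
Reactants: 44 (R)-2-methylpent-4-en-1-yl octadecanoate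
Product: 46 (R)-3-methyl-4-(octadecanoyloxy)butanoic acid, via aldehyde 45 (not isolated)
Conditions: RuCl3·xH2O (cat.), NaIO4, MeCN/EtOAc/H2O, rt
Reagents that add atoms: ruthenium tetroxide, O=[Ru](=O)(=O)=O (formed from RuCl3 and NaIO4); water, O
Why: Ruthenium tetroxide cleaves the terminal alkene through the aldehyde to the carboxylic acid and leaves the ester and the β-stereocentre untouched.

Step 29
Reactants: 38 8-hydroxy O9-TBS 6,12-olide; 46 (R)-3-methyl-4-(octadecanoyloxy)butanoic acid
Product: 47 O9-TBS ether of the target (6S,7S,8S,9R; side chain 3R)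
Conditions: EDC·HCl, DMAP, CH2Cl2, rt
Reagents that add atoms: none
Why: Steglich esterification acylates the only free hydroxyl, O8, and because O9 is still silylated no regiochemical choice or acyl migration arises.

Step 30
Reactants: 47 O9-TBS ether of the target
Product: 48 CNP0114940.1 (target)
Conditions: HF·pyridine, THF/pyridine, 0 °C → rt
Reagents that add atoms: none
Why: Fluoride cleavage of the secondary TBS ether under mildly acidic HF·pyridine conditions avoids the base-induced O8-to-O9 acyl shift and conjugate addition to the α-methylene lactone.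

## Compound list

1 | geranyl acetate | CC(C)=CCC/C(C)=C/COC(C)=O | starting material
2 | (2E)-6,7-epoxy-3,7-dimethyloct-2-en-1-yl acetate (racemic) | CC1(C)OC1CC/C(C)=C/COC(C)=O | intermediate
3 | (2E)-6,7-dihydroxy-3,7-dimethyloct-2-en-1-yl acetate (racemic) | CC(C)(O)C(O)CC/C(C)=C/COC(C)=O | intermediate (not isolated)
4 | (2E)-3-methyl-6-oxohex-2-en-1-yl acetate | O=CCC/C(C)=C/COC(C)=O | intermediate
5 | (2E)-6-hydroxy-3-methylhex-2-en-1-yl acetate | OCCC/C(C)=C/COC(C)=O | intermediate
6 | (2E)-6-chloro-3-methylhex-2-en-1-yl acetate | ClCCC/C(C)=C/COC(C)=O | intermediate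
7 | (2E)-6-chloro-3-methylhex-2-en-1-ol | ClCCC/C(C)=C/CO | intermediate
8 | (2E)-6-chloro-3-methylhex-2-enal | ClCCC/C(C)=C/C=O | intermediate
9 | (E)-but-2-enal (crotonaldehyde) | C/C=C/C=O | starting material
10 | vinylmagnesium bromide | C=C[Mg]Br | starting material
11 | rac-(4E)-hexa-1,4-dien-3-ol | C/C=C/C(O)C=C | intermediate
12 | (1S)-1-[(2S,3S)-3-methyloxiran-2-yl]prop-2-en-1-ol | C[C@@H]1O[C@H]1[C@@H](O)C=C | intermediate
13 | (2R,3S)-2-[(1S)-1-(4-methoxybenzyloxy)prop-2-en-1-yl]-3-methyloxirane | C[C@@H]1O[C@H]1[C@@H](OCc2ccc(OC)cc2)C=C | intermediate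
14 | S-[(2R,3S,4S)-3-hydroxy-4-(4-methoxybenzyloxy)hex-5-en-2-yl] ethanethioate | C[C@@H](SC(C)=O)[C@@H](O)[C@@H](OCc1ccc(OC)cc1)C=C | intermediate
15 | S-[(2R,3S,4S)-3-(tert-butyldimethylsilyloxy)-4-(4-methoxybenzyloxy)hex-5-en-2-yl] ethanethioate | C[C@@H](SC(C)=O)[C@@H](O[Si](C)(C)C(C)(C)C)[C@@H](OCc1ccc(OC)cc1)C=C | intermediate
16 | S-[(2R,3S,4S)-3-(tert-butyldimethylsilyloxy)-5,6-dihydroxy-4-(4-methoxybenzyloxy)hexan-2-yl] ethanethioate (C5 epimers) | C[C@@H](SC(C)=O)[C@@H](O[Si](C)(C)C(C)(C)C)[C@@H](OCc1ccc(OC)cc1)C(O)CO | intermediate (not isolated)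
17 | S-[(2R,3S,4R)-3-(tert-butyldimethylsilyloxy)-4-(4-methoxybenzyloxy)-5-oxopentan-2-yl] ethanethioate | C[C@@H](SC(C)=O)[C@@H](O[Si](C)(C)C(C)(C)C)[C@@H](OCc1ccc(OC)cc1)C=O | intermediate
18 | methyl propiolate | C#CC(=O)OC | starting material
19 | methyl 2-(diisobutylalumanyl)prop-2-enoate | C=C(C(=O)OC)[Al](CC(C)C)CC(C)C | intermediate (not isolated)
20 | methyl (4S,5S,6R)-6-(acetylsulfanyl)-5-(tert-butyldimethylsilyloxy)-3-hydroxy-4-(4-methoxybenzyloxy)-2-methylideneheptanoate (C3 epimers) | C[C@@H](SC(C)=O)[C@@H](O[Si](C)(C)C(C)(C)C)[C@@H](OCc1ccc(OC)cc1)C(O)C(=C)C(=O)OC | intermediate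
21 | methyl (4S,5S,6R)-3-acetoxy-6-(acetylsulfanyl)-5-(tert-butyldimethylsilyloxy)-4-(4-methoxybenzyloxy)-2-methylideneheptanoate (C3 epimers) | C[C@@H](SC(C)=O)[C@@H](O[Si](C)(C)C(C)(C)C)[C@@H](OCc1ccc(OC)cc1)C(OC(C)=O)C(=C)C(=O)OC | intermediate
22 | methyl (2E,4S,5S,6R)-6-(acetylsulfanyl)-5-(tert-butyldimethylsilyloxy)-4-(4-methoxybenzyloxy)-2-[(4,4,5,5-tetramethyl-1,3,2-dioxaborolan-2-yl)methyl]hept-2-enoate | C[C@@H](SC(C)=O)[C@@H](O[Si](C)(C)C(C)(C)C)[C@@H](OCc1ccc(OC)cc1)/C=C(\CB1OC(C)(C)C(C)(C)O1)C(=O)OC | intermediate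
23 | open-chain O6-pinacolboryl hydroxy methyl ester from the allylboration (6S,7S,8S,9S,10R): C1 chloride, C4=C5 E, C11(=C13H2)CO2Me on C7, O8 PMB, O9 TBS, C10 SAc | C[C@@H](SC(C)=O)[C@@H](O[Si](C)(C)C(C)(C)C)[C@@H](OCc1ccc(OC)cc1)[C@@H](C(=C)C(=O)OC)[C@@H](OB1OC(C)(C)C(C)(C)O1)/C=C(\C)CCCCl | intermediate (not isolated)
24 | open-chain cis-α-methylene-γ-lactone (6,12-olide; 6S,7S,8S,9S,10R): C1 chloride, C4=C5 E, O8 PMB, O9 TBS, C10 SAc | C[C@@H](SC(C)=O)[C@@H](O[Si](C)(C)C(C)(C)C)[C@@H](OCc1ccc(OC)cc1)[C@H]1C(=C)C(=O)O[C@H]1/C=C(\C)CCCCl | intermediate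
25 | open-chain C10 thiol, 6,12-diol (6S,7S,8S,9S,10R): C1 chloride, C11=C13 methylidene, O8 PMB, O9 TBS | C[C@@H](S)[C@@H](O[Si](C)(C)C(C)(C)C)[C@@H](OCc1ccc(OC)cc1)[C@@H](C(=C)CO)[C@@H](O)/C=C(\C)CCCCl | intermediate
26 | open-chain C10 thiol, O6,O12-bis(triethylsilyl) ether (6S,7R,8S,9S,10R): C1 chloride, O8 PMB, O9 TBS | C[C@@H](S)[C@@H](O[Si](C)(C)C(C)(C)C)[C@@H](OCc1ccc(OC)cc1)[C@@H](C(=C)CO[Si](CC)(CC)CC)[C@@H](O[Si](CC)(CC)CC)/C=C(\C)CCCCl | intermediate
27 | C1 iodide analogue of 26 | C[C@@H](S)[C@@H](O[Si](C)(C)C(C)(C)C)[C@@H](OCc1ccc(OC)cc1)[C@@H](C(=C)CO[Si](CC)(CC)CC)[C@@H](O[Si](CC)(CC)CC)/C=C(\C)CCCI | intermediate (not isolated)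
28 | eleven-membered cyclic sulfide, S between C1 and C10 (6S,7R,8S,9S,10R): O6/O12 TES, O8 PMB, O9 TBS | CC[Si](CC)(CC)O[C@H]1/C=C(\C)CCCS[C@H](C)[C@@H](O[Si](C)(C)C(C)(C)C)[C@@H](OCc2ccc(OC)cc2)[C@H]1C(=C)CO[Si](CC)(CC)CC | intermediate
29 | corresponding cyclic sulfoxide (sulfur epimers) | CC[Si](CC)(CC)O[C@H]1/C=C(\C)CCCS(=O)[C@H](C)[C@@H](O[Si](C)(C)C(C)(C)C)[C@@H](OCc2ccc(OC)cc2)[C@H]1C(=C)CO[Si](CC)(CC)CC | intermediate (not isolated)
30 | eleven-membered cyclic sulfone (6S,7R,8S,9S,10R): O6/O12 TES, O8 PMB, O9 TBS; key-step precursor | CC[Si](CC)(CC)O[C@H]1/C=C(\C)CCCS(=O)(=O)[C@H](C)[C@@H](O[Si](C)(C)C(C)(C)C)[C@@H](OCc2ccc(OC)cc2)[C@H]1C(=C)CO[Si](CC)(CC)CC | intermediate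
31 | 1-bromo derivative of sulfone 30 (C1 epimers) | CC[Si](CC)(CC)O[C@H]1/C=C(\C)CCC(Br)S(=O)(=O)[C@H](C)[C@@H](O[Si](C)(C)C(C)(C)C)[C@@H](OCc2ccc(OC)cc2)[C@H]1C(=C)CO[Si](CC)(CC)CC | intermediate (not isolated)
32 | bicyclic thiirane 1,1-dioxide spanning C1 and C10, C2 and C9 cis on the three-membered ring (configuration at C1/C10 not specified) | CC[Si](CC)(CC)O[C@H]1/C=C(\C)CCC2C(C)(S2(=O)=O)[C@@H](O[Si](C)(C)C(C)(C)C)[C@@H](OCc3ccc(OC)cc3)[C@H]1C(=C)CO[Si](CC)(CC)CC | intermediate (not isolated)
33 | protected ten-membered (1(10)Z,4E)-diene (6S,7R,8S,9R): O6/O12 TES, O8 PMB, O9 TBS; key-step product | CC[Si](CC)(CC)O[C@H]1/C=C(\C)CC/C=C(/C)[C@@H](O[Si](C)(C)C(C)(C)C)[C@@H](OCc2ccc(OC)cc2)[C@H]1C(=C)CO[Si](CC)(CC)CC | intermediate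
34 | ten-membered 6,12-diol (6S,7S,8S,9R): O8 PMB, O9 TBS | O[C@H]1/C=C(\C)CC/C=C(/C)[C@@H](O[Si](C)(C)C(C)(C)C)[C@@H](OCc2ccc(OC)cc2)[C@H]1C(=C)CO | intermediate
35 | 6-hydroxy-12-al (enal) from 34 | O[C@H]1/C=C(\C)CC/C=C(/C)[C@@H](O[Si](C)(C)C(C)(C)C)[C@@H](OCc2ccc(OC)cc2)[C@H]1C(=C)C=O | intermediate (not isolated)
36 | 6,12-lactol (C12 epimers) | C=C1C(O)O[C@H]2/C=C(\C)CC/C=C(/C)[C@@H](O[Si](C)(C)C(C)(C)C)[C@@H](OCc3ccc(OC)cc3)[C@@H]12 | intermediate (not isolated)
37 | cis-fused (1(10)Z,4E)-germacradien-6,12-olide with C13 methylidene, O8 PMB, O9 TBS (6S,7S,8S,9R) | C=C1C(=O)O[C@H]2/C=C(\C)CC/C=C(/C)[C@@H](O[Si](C)(C)C(C)(C)C)[C@@H](OCc3ccc(OC)cc3)[C@@H]12 | intermediate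
38 | 8-hydroxy-9-(tert-butyldimethylsilyloxy) analogue of 37 (6S,7R,8S,9R) | C=C1C(=O)O[C@H]2/C=C(\C)CC/C=C(/C)[C@@H](O[Si](C)(C)C(C)(C)C)[C@@H](O)[C@@H]12 | intermediate
39 | (S)-4-benzyl-3-propionyloxazolidin-2-one | CCC(=O)N1[C@@H](Cc2ccccc2)COC1=O | starting material
40 | allyl iodide | C=CCI | starting material
41 | (S)-4-benzyl-3-[(R)-2-methylpent-4-enoyl]oxazolidin-2-one | C=CC[C@@H](C)C(=O)N1[C@@H](Cc2ccccc2)COC1=O | intermediate
42 | (R)-2-methylpent-4-en-1-ol | C=CC[C@@H](C)CO | intermediate
43 | stearoyl chloride (octadecanoyl chloride) | CCCCCCCCCCCCCCCCCC(Cl)=O | starting material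
44 | (R)-2-methylpent-4-en-1-yl octadecanoate | C=CC[C@@H](C)COC(=O)CCCCCCCCCCCCCCCCC | intermediate
45 | (R)-2-methyl-4-oxobutyl octadecanoate | O=CC[C@@H](C)COC(=O)CCCCCCCCCCCCCCCCC | intermediate (not isolated)
46 | (R)-3-methyl-4-(octadecanoyloxy)butanoic acid | OC(=O)C[C@@H](C)COC(=O)CCCCCCCCCCCCCCCCC | intermediate
47 | O9-tert-butyldimethylsilyl ether of the target (6S,7S,8S,9R; side chain 3R) | C=C1C(=O)O[C@H]2/C=C(\C)CC/C=C(/C)[C@@H](O[Si](C)(C)C(C)(C)C)[C@@H](OC(=O)C[C@@H](C)COC(=O)CCCCCCCCCCCCCCCCC)[C@@H]12 | intermediate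
48 | CNP0114940.1 (6S,7S,8S,9R; side chain 3R) | C=C1C(=O)O[C@H]2/C=C(\C)CC/C=C(/C)[C@@H](O)[C@@H](OC(=O)C[C@@H](C)COC(=O)CCCCCCCCCCCCCCCCC)[C@@H]12 | target

## Step count and risks

Total step count: 30.
Longest linear sequence: 20 steps (steps 7–24, then 29 and 30).

The three steps most likely to fail:

Step 21 (key step). The contraction may suffer from a second bromination at C1, from β-elimination of the C9 silyloxy group out of the C10 carbanion, or from erosion of the Z geometry if the episulfone epimerises before it loses SO2. The fallback separates halogenation from ring closure. It sets out from 30: kinetic deprotonation at the unhindered C1 methylene with LiN(SiMe3)2 in THF at −78 °C and quenching with hexachloroethane should give the isolated 1-chloro sulfone F1. F1 is then submitted to the classical Ramberg–Bäcklund reaction with aqueous KOH under phase-transfer conditions, a weak-base regime that favours the cis-episulfone, and the route is rejoined at 33.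

Step 16. Addition of the electron-poor, γ-branched allylboronate to the β,β-disubstituted enal may be too slow at a temperature the thioester and enal tolerate, and facial control by C8 may erode at 90 °C. The fallback replaces the boron reagent by a metal-mediated Barbier reaction at room temperature. It sets out from 20: treatment with NBS/Me2S in CH2Cl2 at 0 °C should give the rearranged (2Z)-allylic bromide F2. Indium-mediated allylation of 8 with F2 in THF/H2O is known to give the syn adducts of such bromides and should deliver the hydroxy ester F3, which is lactonised with PPTS. The route is rejoined at 24.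

Step 19. Intermolecular S-alkylation (oligomers) and disulfide formation may compete with closure of the eleven-membered ring, because the two bulky silyl ethers next to the reacting chain ends disfavour the folded conformer. The fallback moves the ring closure ahead of the silylation. It sets out from 25: the free diol thiol is cyclised under the same high-dilution caesium thiolate conditions, where only sulfur is nucleophilic, to the cyclic sulfide diol F4. F4 is then silylated with Et3SiCl and imidazole, and the route is rejoined at 28.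

Further compounds
F1 | step 21 | 1-chloro derivative of sulfone 30 (C1 epimers; 6S,7R,8S,9S,10R) | CC[Si](CC)(CC)O[C@H]1/C=C(\C)CCC(Cl)S(=O)(=O)[C@H](C)[C@@H](O[Si](C)(C)C(C)(C)C)[C@@H](OCc2ccc(OC)cc2)[C@H]1C(=C)CO[Si](CC)(CC)CC
F2 | step 16 | methyl (2Z,4S,5S,6R)-6-(acetylsulfanyl)-2-(bromomethyl)-5-(tert-butyldimethylsilyloxy)-4-(4-methoxybenzyloxy)hept-2-enoate | C[C@@H](SC(C)=O)[C@@H](O[Si](C)(C)C(C)(C)C)[C@@H](OCc1ccc(OC)cc1)/C=C(\CBr)C(=O)OC
F3 | step 16 | open-chain 6-hydroxy methyl ester (6S,7S,8S,9S,10R): C1 chloride, C11(=C13H2)CO2Me on C7, O8 PMB, O9 TBS, C10 SAc | C[C@@H](SC(C)=O)[C@@H](O[Si](C)(C)C(C)(C)C)[C@@H](OCc1ccc(OC)cc1)[C@@H](C(=C)C(=O)OC)[C@@H](O)/C=C(\C)CCCCl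
F4 | step 19 | eleven-membered cyclic sulfide 6,12-diol (6S,7S,8S,9S,10R): O8 PMB, O9 TBS | O[C@H]1/C=C(\C)CCCS[C@H](C)[C@@H](O[Si](C)(C)C(C)(C)C)[C@@H](OCc2ccc(OC)cc2)[C@H]1C(=C)CO
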